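**Retrosynthetic overview**

1. Numbering: C1 (ester carbinol), C2=C3(CH3), C4, C5, C6 (tertiary carbinol), C7 (isopropyl), C8, C9 (C=O), C10 (quaternary, CH3). The seven-membered ring is C1–C6 plus C10; the five-membered ring is C6–C10.
2. Feature: C1 is an oxygen-bearing carbon bonded to the quaternary C10, and C6 next to it is a hydrated alkene carbon. The array C1(O)–C10–C6=C5 is the product pattern of a [2,3]-Wittig shift, and C1–C5 with that oxygen can pre-exist as a 4-methyl-3,6-dihydro-2H-pyran ring.
3. Target ⇒ anisoylation, alkoxide-directed iPrMgCl 1,4-addition, Saegusa enone ⇒ hydroxy ketone ⇒ C1 inverted by oxidation and Evans–Saksena reduction, C6–OH delivered from the C1 oxygen by iodocarbonate cyclisation ⇒ dienol 19.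
4. Dienol 19 ⇒ [2,3]-Wittig ring expansion (C1–C10 formed, C5–O broken) ⇒ dihydropyran 16 ⇒ ring-closing metathesis ⇒ allyl ether of an (R)-homoallylic alcohol ⇒ asymmetric methallylboration of enal 7 ⇒ 2-methylcyclopentane-1,3-dione.
5. Ring order: five-membered ring (from the dione), pyran ring (metathesis), seven-membered carbocycle (key step). All four stereocentres descend from C5.

Key step: step 8

Assumption: the facial sense of the methallylboration is taken to follow that of allylboration (the reagent made from (+)-Ipc2BOMe, (−)-α-pinene series, adds to the Re face of an aldehyde); if it is the reverse, the reagent from (−)-Ipc2BOMe is used.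

Stereochemical remark: the tethered transition state of step 8 allows one outcome only. The (2R)-pyran gives the target configuration at C10, and the C1 hydroxyl is formed trans to the C10 methyl, which is the face that the C6 hydroxyl needs. C1 is therefore used as the oxygen donor for C6 (steps 9–12) and inverted afterwards (steps 13–14).

**Route**

Step 1
Reactants: 1 2-methylcyclopentane-1,3-dione
Product: 2 3-bromo-2-methylcyclopent-2-en-1-one
Conditions: (COBr)2, DMF (cat.), CH2Cl2, 0 °C → rt
Reagents that add atoms: oxalyl bromide, BrC(=O)C(=O)Br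
Why: The enolised dione reacts as a vinylogous acid: the Vilsmeier-type bromoiminium species activates the enol oxygen and bromide adds and eliminates to give the β-bromo enone (vinylogous acyl bromide formation).

Step 2
Reactants: 2 3-bromo-2-methylcyclopent-2-en-1-one
Product: 3 7-bromo-6-methyl-1,4-dioxaspiro[4.4]non-6-ene
Conditions: TMSOCH2CH2OTMS, TMSOTf (cat.), CH2Cl2, −78 → −20 °C
Reagents that add atoms: 1,2-bis(trimethylsilyloxy)ethane, C[Si](C)(C)OCCO[Si](C)(C)C
Why: Noyori ketalisation masks the carbonyl under aprotic conditions at low temperature, so the double bond should stay in place and the later organolithium steps become possible.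

Step 3
Reactants: 3 7-bromo-6-methyl-1,4-dioxaspiro[4.4]non-6-ene; 4 N,N-dimethylformamide
Product: 7 6-methyl-1,4-dioxaspiro[4.4]non-6-ene-7-carbaldehyde, via vinyllithium 5 (not isolated), via lithium hemiaminal alkoxide 6 (not isolated)
Conditions: t-BuLi (2.1 equiv), THF, −78 °C; DMF, −78 → 0 °C; then H2O
Reagents that add atoms: none
Why: Bromine–lithium exchange (the second equivalent of t-BuLi destroys t-BuBr) gives the vinyllithium, which is formylated by DMF (Bouveault formylation); the tetrahedral adduct collapses to the aldehyde only on work-up, so no second addition should occur.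

Step 4
Reactants: 8 (2-methylprop-2-en-1-yl)magnesium chloride; 9 (+)-B-methoxydiisopinocampheylborane
Product: 10 B-(2-methylprop-2-en-1-yl)diisopinocampheylborane
Conditions: Et2O, −78 °C → rt; filtration under argon; used as solution
Reagents that add atoms: none
Why: Transmetalation from magnesium to boron gives the Brown methallylborane, and removal of MgCl(OMe) gives the salt-free reagent that reacts with aldehydes at low temperature.

Step 5
Reactants: 7 6-methyl-1,4-dioxaspiro[4.4]non-6-ene-7-carbaldehyde; 10 B-(2-methylprop-2-en-1-yl)diisopinocampheylborane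
Product: 12 (1R)-3-methyl-1-(6-methyl-1,4-dioxaspiro[4.4]non-6-en-7-yl)but-3-en-1-ol, via borinate ester 11 (not isolated)
Conditions: Et2O, −78 °C; then 3 M NaOH, 30 % H2O2, 0 °C → rt
Reagents that add atoms: none
Why: Brown asymmetric methallylboration through a closed chair transition state: the isopinocampheyl groups of the (−)-α-pinene series should direct the methallyl group to the Re face of the aldehyde and set C5 as (R), and oxidative work-up cleaves the borinate.

Step 6
Reactants: 12 (1R)-3-methyl-1-(6-methyl-1,4-dioxaspiro[4.4]non-6-en-7-yl)but-3-en-1-ol; 13 3-bromoprop-1-ene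
Product: 15 7-[(1R)-3-methyl-1-(prop-2-en-1-yloxy)but-3-en-1-yl]-6-methyl-1,4-dioxaspiro[4.4]non-6-ene, via sodium alkoxide 14 (not isolated)
Conditions: NaH, THF–DMF, 0 °C; allyl bromide, n-Bu4NI (cat.), rt
Reagents that add atoms: none
Why: Williamson ether synthesis: the sodium alkoxide is alkylated by allyl bromide (SN2) and the C5 stereocentre is not touched.

Step 7
Reactants: 15 7-[(1R)-3-methyl-1-(prop-2-en-1-yloxy)but-3-en-1-yl]-6-methyl-1,4-dioxaspiro[4.4]non-6-ene
Product: 16 (2R)-4-methyl-2-(6-methyl-1,4-dioxaspiro[4.4]non-6-en-7-yl)-3,6-dihydro-2H-pyran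
Conditions: second-generation Grubbs catalyst (5 mol %), CH2Cl2, 40 °C
Reagents that add atoms: none
Why: Ring-closing metathesis of the allyl ether alkene with the 1,1-disubstituted methallyl alkene closes the dihydropyran with its trisubstituted C2=C3 bond and releases ethene; the tetrasubstituted cyclopentene alkene should be inert to the catalyst.

Step 8
Reactants: 16 (2R)-4-methyl-2-(6-methyl-1,4-dioxaspiro[4.4]non-6-en-7-yl)-3,6-dihydro-2H-pyran
Product: 19 bicyclic dienol (C1 hydroxyl trans to the C10 methyl; C2=C3 and C5=C6; C9 ethylene ketal), via lithiated ether 17 (not isolated), via lithium alkoxide 18 (not isolated)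
Conditions: s-BuLi (1.3 equiv), THF, −78 → −30 °C; then H2O
Reagents that add atoms: none
Why: Proposed new method: s-BuLi removes one of the C1 hydrogens (allylic and alpha to oxygen; an amide base is too weak for an unactivated allyl ether) and the carbanion bonds to C10 through a five-membered transition state C1–O–C5–C6–C10 while the C5–O bond breaks suprafacially and C5=C6 appears, a [2,3]-Wittig rearrangement. The closest known reactions are the [2,3]-Wittig rearrangements of open-chain bis-allylic ethers and the ring contractions of large-ring bis-allylic ethers to carbocycles; a shift across a six-membered ether whose carbanion carbon sits in the ring is not established. The seven-membered carbocycle (C1, C2, C3, C4, C5, C6, C10) closes by sigmatropic ring expansion: the five pyran carbons are joined to C6 and C10 and the ring oxygen is expelled from the ring as the C1 alkoxide, through a transition state shaped like an 8-oxabicyclo[3.2.1]oct-2-ene. C10 is controlled by C5: the C2–C3–C4 bridge forces C4 into the inside position at C5 (the only arrangement that gives a cis C5=C6 in a seven-membered ring), so the oxygen bridge can lie on one face of the cyclopentene only and the (R) centre is transferred completely to C10. C1 is controlled by the same bicyclic geometry: its oxygen eclipses C6 while the C2 arm lies on the side of the C10 methyl, so the hydroxyl must come out trans to that methyl. The step needs lithiation at C1 and not at C5 and a [2,3] and not a [1,2] shift: the C1 methylene is the less substituted and kinetically more acidic site, low temperature holds back the radical-pair [1,2] path (which would give a cyclopentenol), and the cost is the allylic 1,3-strain between C4 and the C10 methyl in the transition state.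

Step 9
Reactants: 19 bicyclic dienol
Product: 20 tert-butyl carbonate of dienol 19
Conditions: Boc2O, DMAP (cat.), MeCN, rt
Reagents that add atoms: di-tert-butyl dicarbonate, CC(C)(C)OC(=O)OC(=O)OC(C)(C)C
Why: DMAP-catalysed acylation of the secondary alcohol gives the tert-butyl carbonate that will serve as the internal oxygen nucleophile; no stereocentre is touched.

Step 10
Reactants: 20 tert-butyl carbonate of dienol 19
Product: 21 cyclic carbonate of the C1 and C6 oxygens with iodine at C5 (iodine trans to the C6 oxygen; both oxygens trans to the C10 methyl; C9 ethylene ketal)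
Conditions: IBr, toluene, −85 °C; aq Na2S2O3
Reagents that add atoms: iodine monobromide, BrI
Why: Iodocarbonate cyclisation of a homoallylic tert-butyl carbonate: the iodonium ion forms on the open, methyl-side face of C5=C6 and the carbonyl oxygen tethered to C1 attacks the more substituted C6 from the other face (6-exo, loss of the tert-butyl group), which sets C6–O cis to C1–O and trans to the C10 methyl, while C2=C3 is deactivated by the allylic carbonate.

Step 11
Reactants: 21 cyclic iodocarbonate
Product: 22 epoxy alcohol (C5–C6 epoxide on the face of the C1 hydroxyl; both trans to the C10 methyl; C9 ethylene ketal)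
Conditions: K2CO3, MeOH, rt
Reagents that add atoms: none
Why: Methanolysis of the cyclic carbonate frees the C6 alkoxide, which displaces the antiperiplanar iodide at C5 (intramolecular Williamson reaction, inversion at C5) and leaves the C6–O configuration unchanged.

Step 12
Reactants: 22 epoxy alcohol
Product: 23 syn-1,3-diol (C1–OH and C6–OH cis to each other and trans to the C10 methyl; C9 ethylene ketal)
Conditions: LiAlH4, THF, 0 → 50 °C; then H2O
Reagents that add atoms: none
Why: Hydride opens the trisubstituted epoxide by SN2 attack at the less substituted C5 from the open face, so the tertiary C6–O bond and its configuration are kept.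

Step 13
Reactants: 23 syn-1,3-diol
Product: 24 hydroxy enone (C1 ketone conjugated with C2=C3; C6–OH trans to the C10 methyl; C9 ethylene ketal)
Conditions: Dess–Martin periodinane, CH2Cl2, rt
Reagents that add atoms: none
Why: Dess–Martin oxidation converts the secondary allylic alcohol to the enone while the tertiary C6 alcohol cannot be oxidised; the C1 stereocentre is removed on purpose so that it can be reset.

Step 14
Reactants: 24 hydroxy enone
Product: 25 anti-1,3-diol (C1–OH cis and C6–OH trans to the C10 methyl; C9 ethylene ketal)
Conditions: Me4NBH(OAc)3, MeCN–AcOH (1:1), −30 → 0 °C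
Reagents that add atoms: none
Why: Evans–Saksena reduction: the C6 hydroxyl exchanges an acetate on boron and hydride is delivered within the molecule to the face of the C1 carbonyl that is syn to the C6 oxygen, so the new C1 hydroxyl should be anti to the C6 hydroxyl and cis to the C10 methyl, as in the target; the reagent reduces only the directed carbonyl (1,2).

Step 15
Reactants: 25 anti-1,3-diol
Product: 26 keto diol (C9 ketone; C1–OH cis and C6–OH trans to the C10 methyl)
Conditions: PPTS, acetone–H2O (4:1), 45 °C
Reagents that add atoms: water, O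
Why: Acid-catalysed hydrolysis of the dioxolane under buffered conditions that should spare the allylic and the tertiary alcohol; no stereocentre is touched.

Step 16
Reactants: 26 keto diol
Product: 27 tris(trimethylsilyl) compound (C8=C9 silyl enol ether; C1 and C6 trimethylsilyl ethers)
Conditions: TMSOTf (3.5 equiv), Et3N, CH2Cl2, 0 °C
Reagents that add atoms: trimethylsilyl trifluoromethanesulfonate, C[Si](C)(C)OS(=O)(=O)C(F)(F)F
Why: Soft enolisation and silylation give the only possible enol ether (C10 is quaternary) and cap both hydroxyls, which protects the β-hydroxy ketone against retro-aldol cleavage and the allylic alcohol against oxidation in the next step.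

Step 17
Reactants: 27 tris(trimethylsilyl) compound
Product: 29 enone diol (C7=C8–C9=O; free C1 and C6 hydroxyls), via silylated enone 28 (not isolated)
Conditions: Pd(OAc)2 (1.1 equiv), MeCN, rt; then citric acid, MeOH, 0 °C
Reagents that add atoms: none
Why: Saegusa–Ito oxidation: divalent palladium converts the silyl enol ether to a palladium enolate and β-hydride elimination gives the C7=C8 enone; mild acidic methanolysis then removes both trimethylsilyl ethers.

Step 18
Reactants: 29 enone diol; 30 isopropylmagnesium chloride
Product: 32 keto diol with the C7 isopropyl group cis to the C6 hydroxyl (C1–OH cis to the C10 methyl; C9 ketone), via magnesium enolate 31 (not isolated)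
Conditions: iPrMgCl (4 equiv), THF, −78 → −20 °C; then H2O
Reagents that add atoms: none
Why: Alkoxide-directed (ligand-assisted) conjugate addition of a Grignard reagent to a γ-oxido enone: the chloromagnesium alkoxide at C6 binds a further equivalent of iPrMgCl and should deliver isopropyl to C7 on its own face, setting C7 cis to the C6 hydroxyl; 1,2-addition is held back by the quaternary C10 next to the carbonyl.

Step 19
Reactants: 32 keto diol with C7 isopropyl; 33 4-methoxybenzoyl chloride
Product: 34 CNP0246512.2 (4-methoxybenzoate of 32 at the C1 oxygen)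
Conditions: Et3N, DMAP (cat.), CH2Cl2, 0 °C → rt
Reagents that add atoms: none
Why: DMAP-catalysed acyl transfer esterifies the secondary allylic alcohol, the tertiary C6 hydroxyl being too hindered to react; no stereocentre is touched and the product is (1R,6S,7R,10S) in the numbering used here.

**Compound list**

1 | 2-methylcyclopentane-1,3-dione | CC1C(=O)CCC1=O | starting material
2 | 3-bromo-2-methylcyclopent-2-en-1-one | CC1=C(Br)CCC1=O | intermediate
3 | 7-bromo-6-methyl-1,4-dioxaspiro[4.4]non-6-ene | BrC1=C(C)C2(CC1)OCCO2 | intermediate
4 | N,N-dimethylformamide | CN(C)C=O | starting material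
5 | (6-methyl-1,4-dioxaspiro[4.4]non-6-en-7-yl)lithium | [Li]C1=C(C)C2(CC1)OCCO2 | intermediate
6 | lithium (dimethylamino)(6-methyl-1,4-dioxaspiro[4.4]non-6-en-7-yl)methanolate | [Li]OC(N(C)C)C1=C(C)C2(CC1)OCCO2 | intermediate
7 | 6-methyl-1,4-dioxaspiro[4.4]non-6-ene-7-carbaldehyde | O=CC1=C(C)C2(CC1)OCCO2 | intermediate
8 | (2-methylprop-2-en-1-yl)magnesium chloride | CC(=C)C[Mg]Cl | starting material
9 | (+)-B-methoxydiisopinocampheylborane ((−)-α-pinene series) | COB([C@H]1C[C@H]2C[C@@H]([C@@H]1C)C2(C)C)[C@H]1C[C@H]2C[C@@H]([C@@H]1C)C2(C)C | starting material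
10 | B-(2-methylprop-2-en-1-yl)diisopinocampheylborane ((−)-α-pinene series) | CC(=C)CB([C@H]1C[C@H]2C[C@@H]([C@@H]1C)C2(C)C)[C@H]1C[C@H]2C[C@@H]([C@@H]1C)C2(C)C | intermediate
11 | diisopinocampheylborinate ester of alcohol 12 | CC(=C)C[C@@H](OB([C@H]1C[C@H]2C[C@@H]([C@@H]1C)C2(C)C)[C@H]1C[C@H]2C[C@@H]([C@@H]1C)C2(C)C)C1=C(C)C2(CC1)OCCO2 | intermediate
12 | (1R)-3-methyl-1-(6-methyl-1,4-dioxaspiro[4.4]non-6-en-7-yl)but-3-en-1-ol | CC(=C)C[C@@H](O)C1=C(C)C2(CC1)OCCO2 | intermediate
13 | 3-bromoprop-1-ene | C=CCBr | starting material
14 | sodium alkoxide of alcohol 12 | [Na]O[C@H](CC(C)=C)C1=C(C)C2(CC1)OCCO2 | intermediate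
15 | 7-[(1R)-3-methyl-1-(prop-2-en-1-yloxy)but-3-en-1-yl]-6-methyl-1,4-dioxaspiro[4.4]non-6-ene | C=CCO[C@H](CC(C)=C)C1=C(C)C2(CC1)OCCO2 | intermediate
16 | (2R)-4-methyl-2-(6-methyl-1,4-dioxaspiro[4.4]non-6-en-7-yl)-3,6-dihydro-2H-pyran | CC1=CCO[C@H](C1)C2=C(C)C3(CC2)OCCO3 | intermediate
17 | 6-lithio derivative of pyran 16 (lithium at C1 of the numbering used here) | CC1=CC([Li])O[C@H](C1)C2=C(C)C3(CC2)OCCO3 | intermediate
18 | lithium alkoxide of dienol 19 | [Li]O[C@H]2C=C(C)CC=C3CCC4(OCCO4)[C@@]23C | intermediate
19 | bicyclic dienol, (1S,10R) in the numbering used here (C1–OH trans to the C10 methyl; C2=C3; C5=C6; C9 ethylene ketal) | O[C@H]2C=C(C)CC=C3CCC4(OCCO4)[C@@]23C | intermediate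
20 | tert-butyl carbonate of dienol 19 | CC(C)(C)OC(=O)O[C@H]2C=C(C)CC=C3CCC4(OCCO4)[C@@]23C | intermediate
21 | cyclic carbonate of the C1 and C6 oxygens with iodine at C5 (iodine trans to the C6 oxygen; C9 ethylene ketal) | O=C1O[C@H]2C=C(C)C[C@H](I)[C@]3(O1)CCC4(OCCO4)[C@@]23C | intermediate
22 | epoxy alcohol (C5–C6 epoxide cis to the C1 hydroxyl and trans to the C10 methyl; C9 ethylene ketal) | O[C@H]2C=C(C)C[C@H]1O[C@]13CCC4(OCCO4)[C@@]23C | intermediate
23 | syn-1,3-diol (C1–OH and C6–OH both trans to the C10 methyl; C9 ethylene ketal) | O[C@H]2C=C(C)CC[C@]3(O)CCC4(OCCO4)[C@@]23C | intermediate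
24 | hydroxy enone (C1 ketone; C6–OH trans to the C10 methyl; C9 ethylene ketal) | O=C2C=C(C)CC[C@]3(O)CCC4(OCCO4)[C@@]23C | intermediate
25 | anti-1,3-diol (C1–OH cis and C6–OH trans to the C10 methyl; C9 ethylene ketal) | O[C@@H]2C=C(C)CC[C@]3(O)CCC4(OCCO4)[C@@]23C | intermediate
26 | keto diol (C9 ketone; C1–OH cis and C6–OH trans to the C10 methyl) | O[C@@H]2C=C(C)CC[C@]3(O)CCC(=O)[C@@]23C | intermediate
27 | tris(trimethylsilyl) compound (C8=C9 silyl enol ether; C1 and C6 trimethylsilyl ethers) | C[Si](C)(C)O[C@@H]2C=C(C)CC[C@]3(O[Si](C)(C)C)CC=C(O[Si](C)(C)C)[C@@]23C | intermediate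
28 | bis(trimethylsilyl) ether of enone 29 | C[Si](C)(C)O[C@@H]2C=C(C)CC[C@]3(O[Si](C)(C)C)C=CC(=O)[C@@]23C | intermediate
29 | enone diol (C7=C8–C9=O; free C1 and C6 hydroxyls) | O[C@@H]2C=C(C)CC[C@]3(O)C=CC(=O)[C@@]23C | intermediate
30 | isopropylmagnesium chloride | CC(C)[Mg]Cl | starting material
31 | tris(chloromagnesium) species (C1 and C6 alkoxides; C8=C9 enolate; isopropyl at C7) | Cl[Mg]O[C@@H]2C=C(C)CC[C@]3(O[Mg]Cl)[C@@H](C(C)C)C=C(O[Mg]Cl)[C@@]23C | intermediate
32 | keto diol with the C7 isopropyl cis to the C6 hydroxyl (C1–OH cis to the C10 methyl; C9 ketone) | O[C@@H]2C=C(C)CC[C@]3(O)[C@@H](C(C)C)CC(=O)[C@@]23C | intermediate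
33 | 4-methoxybenzoyl chloride | COc1ccc(cc1)C(Cl)=O | starting material
34 | CNP0246512.2 | COc1ccc(C(=O)O[C@@H]2C=C(C)CC[C@]3(O)[C@@H](C(C)C)CC(=O)[C@@]23C)cc1 | target

**Step count**

Total step count: 19. Longest linear sequence: 18 steps (steps 1–3 and 5–19; step 4 is a one-step branch).

**Steps most likely to fail**

1) Step 8 (ring-expanding [2,3]-Wittig). The rearrangement may lose to the [1,2]-shift of the radical pair, to lithiation at C5, or to simple inertness caused by the allylic strain between C4 and the C10 methyl in the transition state. The fallback closes the seven-membered ring by a divinylcyclopropane–cycloheptadiene (Cope) rearrangement, a known route to fused cyclohepta-1,4-dienes. It sets out from aldehyde 7 and comes back at dienol 19.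
- Still–Gennari olefination of 7 with methyl 2-[bis(2,2,2-trifluoroethoxy)phosphoryl]propanoate (KN(SiMe3)2, 18-crown-6, THF, −78 °C) should give the (Z)-enoate methyl (2Z)-2-methyl-3-(6-methyl-1,4-dioxaspiro[4.4]non-6-en-7-yl)prop-2-enoate F1.
- Reduction with i-Bu2AlH gives the (Z)-allylic alcohol F2.
- Charette asymmetric cyclopropanation (Et2Zn, CH2I2, the tartramide-derived butyl dioxaborolane ligand of the enantiomeric series that delivers methylene to the required face) gives the cyclopropylmethanol F3, with the cyclopentenyl group and the CH2OH group cis.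
- Dess–Martin oxidation gives the cyclopropanecarbaldehyde F4, which cannot epimerise because its alpha carbon is quaternary.
- Takai-type boron olefination (CrCl2, Cl2CHBpin, LiI, THF) gives the (E)-vinylboronate F5.
- Heating (toluene or xylene, 110–140 °C) should give the allylic boronate F6 through the boat transition state. The (E)-boryl group is exo and the C10 methyl endo, so boron ends trans to the methyl; the cis methyl on the cyclopentene makes this step slow.
- Oxidation with NaBO3·4H2O proceeds with retention and returns to 19.

2) Step 10 (iodocarbonate cyclisation). The carbonate may close onto the allylic C2=C3 bond, or closure at the hindered, fully substituted C6 may be too slow and the iodonium ion may revert or eliminate. The fallback replaces tethered delivery by an intermolecular anti-hydration. It sets out from dienol 19 and comes back at hydroxy enone 24.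
- Dess–Martin oxidation of 19 gives the dienone F7, in which C2=C3 is deactivated.
- NBS in aqueous acetone at 0 °C should give the bromohydrin F8. The bromonium ion forms on the methyl-side face, the only open face of C5=C6 in the folded cycloheptadienone, and water enters at the more substituted C6 from the other face.
- Bu3SnH with AIBN in benzene at 80 °C removes the bromine and returns to 24.

3) Step 18 (directed conjugate addition). The Grignard reagent may add 1,2 to the carbonyl, or isopropyl may be delivered to the wrong face if the magnesium alkoxide does not direct. The fallback sets C7 by hydride delivery instead of carbon delivery. It sets out from the silylated enone 28 (isolated by leaving out the methanolysis of step 17) and comes back at keto diol 32.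
- iPr2CuLi with TMSCl in THF at −78 °C gives the silyl enol ether F9, as a mixture at C7 that does not matter.
- A second Saegusa–Ito oxidation (Pd(OAc)2, MeCN) gives the β-isopropyl enone F10.
- Conjugate reduction with [(Ph3P)CuH]6 (Stryker's reagent) should deliver hydride to C7 from the face opposite the C6 trimethylsilyloxy group, giving the bis(trimethylsilyl) ether F11 with isopropyl cis to the C6 oxygen.
- Citric acid in methanol returns to 32.

Further compounds
F1 | step 8 | methyl (2Z)-2-methyl-3-(6-methyl-1,4-dioxaspiro[4.4]non-6-en-7-yl)prop-2-enoate | COC(=O)/C(C)=C\C1=C(C)C2(CC1)OCCO2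
F2 | step 8 | (2Z)-2-methyl-3-(6-methyl-1,4-dioxaspiro[4.4]non-6-en-7-yl)prop-2-en-1-ol | OC/C(C)=C\C1=C(C)C2(CC1)OCCO2
F3 | step 8 | [1-methyl-2-(6-methyl-1,4-dioxaspiro[4.4]non-6-en-7-yl)cyclopropyl]methanol (CH2OH and cyclopentenyl cis) | C[C@@]1(CO)C[C@@H]1C2=C(C)C3(CC2)OCCO3
F4 | step 8 | 1-methyl-2-(6-methyl-1,4-dioxaspiro[4.4]non-6-en-7-yl)cyclopropane-1-carbaldehyde (CHO and cyclopentenyl cis) | C[C@@]1(C=O)C[C@@H]1C2=C(C)C3(CC2)OCCO3
F5 | step 8 | (E)-vinylboronate: pinacol ester of 2-[1-methyl-2-(6-methyl-1,4-dioxaspiro[4.4]non-6-en-7-yl)cyclopropyl]ethenylboronic acid | C[C@@]1(/C=C/B2OC(C)(C)C(C)(C)O2)C[C@@H]1C3=C(C)C4(CC3)OCCO4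
F6 | step 8 | allylic pinacol boronate of the bicyclic diene (boron at C1 trans to the C10 methyl; C9 ethylene ketal) | CC1(C)OB(OC1(C)C)[C@H]2C=C(C)CC=C3CCC4(OCCO4)[C@@]23C
F7 | step 10 | bicyclic dienone (C1 ketone; C2=C3; C5=C6; C9 ethylene ketal) | O=C2C=C(C)CC=C3CCC4(OCCO4)[C@@]23C
F8 | step 10 | bromohydrin (C5 bromide trans to the C6 hydroxyl; C6–OH trans to the C10 methyl; C1 ketone; C9 ethylene ketal) | O=C2C=C(C)C[C@H](Br)[C@]3(O)CCC4(OCCO4)[C@@]23C
F9 | step 18 | tris(trimethylsilyl) 1,4-adduct (C8=C9 silyl enol ether; isopropyl at C7 of either configuration) | C[Si](C)(C)O[C@@H]2C=C(C)CC[C@]3(O[Si](C)(C)C)C(C(C)C)C=C(O[Si](C)(C)C)[C@@]23C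
F10 | step 18 | β-isopropyl enone bis(trimethylsilyl) ether (C7=C8 with isopropyl on C7) | C[Si](C)(C)O[C@@H]2C=C(C)CC[C@]3(O[Si](C)(C)C)C(C(C)C)=CC(=O)[C@@]23C
F11 | step 18 | bis(trimethylsilyl) ether of keto diol 32 | C[Si](C)(C)O[C@@H]2C=C(C)CC[C@]3(O[Si](C)(C)C)[C@@H](C(C)C)CC(=O)[C@@]23C
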